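**Retrosynthetic overview**
1. Target 12 ⇒ two successive electrophilic methylsulfenylations of 4,6-dibromoindole 9: first at C3 (10), then a second one with C3→C2 sulfur migration.
2. 9 ⇒ protodecarboxylation of acid 8 ⇐ saponification of ester 6.
3. 6 ⇒ Hemetsberger–Knittel thermolysis of azidocinnamate 4; the pyrrole ring is the only ring formed, closed onto the existing dibromobenzene ring through N–C7a.
4. 4 ⇒ intermolecular aldol (Knoevenagel-type) condensation of 2,4-dibromobenzaldehyde 1 with ethyl azidoacetate 2; this key C–C bond becomes C2–C3 of the indole.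

Assumption: the target has no stereocentre (it is achiral), so "single enantiomer" requires no stereocontrol; the only stereo-element in the route is the alkene geometry of 4, which is lost in step 2.

**Route**

Step 1
Reactants: 1 2,4-dibromobenzaldehyde; 2 ethyl azidoacetate
Product: 4 ethyl (Z)-2-azido-3-(2,4-dibromophenyl)prop-2-enoate, via ethyl 2-azido-3-(2,4-dibromophenyl)-3-hydroxypropanoate 3 (not isolated)
Conditions: NaOEt (4 equiv), 2 (4 equiv), EtOH, −15 → 0 °C, 4 h; then ice-water, filter
Reagents that add atoms: none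
Why: Ethoxide forms the ester enolate of 2, which adds to the non-enolisable aldehyde 1 (intermolecular aldol addition) and adduct 3 dehydrates by E1cB to the conjugated, thermodynamically preferred Z-azidocinnamate (Knoevenagel-type aldol condensation, first stage of the Hemetsberger–Knittel indole synthesis); no stereocentre remains.

Step 2
Reactants: 4 ethyl (Z)-2-azido-3-(2,4-dibromophenyl)prop-2-enoate
Product: 6 ethyl 4,6-dibromo-1H-indole-2-carboxylate, via ethyl 2-(2,4-dibromophenyl)-2H-azirine-3-carboxylate 5 (not isolated)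
Conditions: xylenes, 140 °C (reflux), 3 h; 4 added slowly as a dilute solution to the refluxing solvent
Reagents that add atoms: none
Why: Hemetsberger–Knittel thermolysis: loss of N2 gives the azirine/vinyl nitrene, which cyclises onto the only free ortho position (the other carries Br) and rearomatises by H-shift, so only the 4,6-dibromo isomer can form.

Step 3
Reactants: 6 ethyl 4,6-dibromo-1H-indole-2-carboxylate
Product: 8 4,6-dibromo-1H-indole-2-carboxylic acid, via sodium 4,6-dibromo-1H-indole-2-carboxylate 7 (not isolated)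
Conditions: NaOH (3 equiv), EtOH/H2O, 80 °C, 2 h; then 2 M HCl to pH 2, filter
Reagents that add atoms: sodium hydroxide, [Na+].[OH-]
Why: Ordinary ester saponification (BAc2) followed by acidification; the aryl bromides are not activated towards SNAr and survive.

Step 4
Reactants: 8 4,6-dibromo-1H-indole-2-carboxylic acid
Product: 9 4,6-dibromo-1H-indole
Conditions: Cu powder (0.15 equiv), quinoline, 215 °C, 1.5 h, Ar; then dilute HCl/EtOAc work-up
Reagents that add atoms: none
Why: Copper-catalysed protodecarboxylation of an indole-2-carboxylic acid in quinoline, the standard finish of a Hemetsberger sequence, which is tolerated by ring bromides in the absence of added ligand or base.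

Step 5
Reactants: 9 4,6-dibromo-1H-indole
Product: 10 4,6-dibromo-3-(methylsulfanyl)-1H-indole
Conditions: MeSCl (1.05 equiv; from MeSSMe + SO2Cl2, CH2Cl2, −20 °C), added to 9 in DMF, 0 °C → rt, 1 h; aq NaHCO3
Reagents that add atoms: methanesulfenyl chloride, CSCl (made in the flask from dimethyl disulfide, CSSC)
Why: Electrophilic aromatic substitution (sulfenylation) at C3, the most nucleophilic indole position; in DMF with one equivalent the reaction stops cleanly at the mono-sulfide.

Step 6
Reactants: 10 4,6-dibromo-3-(methylsulfanyl)-1H-indole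
Product: 12 4,6-dibromo-2,3-bis(methylsulfanyl)-1H-indole, via 4,6-dibromo-3,3-bis(methylsulfanyl)-3H-indole 11 (not isolated)
Conditions: MeSCl (1.2 equiv; from MeSSMe + SO2Cl2, CH2Cl2, −20 °C), CH2Cl2, 0 °C → rt, 2 h; aq NaHCO3
Reagents that add atoms: methanesulfenyl chloride, CSCl (made in the flask from dimethyl disulfide, CSSC)
Why: Second electrophilic sulfenylation of a 3-indolyl sulfide: attack at C3 gives the 3,3-bis(sulfide) indoleninium 11 (as its hydrochloride), a 1,2-shift of MeS to C2 through an episulfonium ion and loss of the C2 proton restore the indole (Plancher-type migration); both sulfur groups are identical, so there is no regiochemical issue.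

**Compound list**
1 | 2,4-dibromobenzaldehyde | O=Cc1ccc(Br)cc1Br | starting material
2 | ethyl azidoacetate | CCOC(=O)CN=[N+]=[N-] | starting material
3 | ethyl 2-azido-3-(2,4-dibromophenyl)-3-hydroxypropanoate (racemic diastereomer mixture) | CCOC(=O)C(N=[N+]=[N-])C(O)c1ccc(Br)cc1Br | intermediate (not isolated)
4 | ethyl (Z)-2-azido-3-(2,4-dibromophenyl)prop-2-enoate | CCOC(=O)/C(N=[N+]=[N-])=C/c1ccc(Br)cc1Br | intermediate
5 | ethyl 2-(2,4-dibromophenyl)-2H-azirine-3-carboxylate (racemic) | CCOC(=O)C1=NC1c1ccc(Br)cc1Br | intermediate (not isolated)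
6 | ethyl 4,6-dibromo-1H-indole-2-carboxylate | CCOC(=O)c1cc2c(Br)cc(Br)cc2[nH]1 | intermediate
7 | sodium 4,6-dibromo-1H-indole-2-carboxylate | [Na+].[O-]C(=O)c1cc2c(Br)cc(Br)cc2[nH]1 | intermediate (not isolated)
8 | 4,6-dibromo-1H-indole-2-carboxylic acid | OC(=O)c1cc2c(Br)cc(Br)cc2[nH]1 | intermediate
9 | 4,6-dibromo-1H-indole | Brc1cc(Br)c2cc[nH]c2c1 | intermediate
10 | 4,6-dibromo-3-(methylsulfanyl)-1H-indole | CSc1c[nH]c2cc(Br)cc(Br)c12 | intermediate
11 | 4,6-dibromo-3,3-bis(methylsulfanyl)-3H-indole | CSC1(SC)C=Nc2cc(Br)cc(Br)c21 | intermediate (not isolated)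
12 | 4,6-dibromo-2,3-bis(methylsulfanyl)-1H-indole | CSc1[nH]c2cc(Br)cc(Br)c2c1SC | target

**Totals**
Total step count: 6. Longest linear sequence: 6 steps (1 → 12).

**Steps most likely to fail, with fallbacks**

Step 1 (base-sensitive azidoacetate, ortho-bromo hindrance, often moderate yield). The fallback sets out from 1 and comes back at 4. Horner–Wadsworth–Emmons olefination of 1 with triethyl phosphonoacetate (NaH, THF, 0 °C → rt) gives ethyl (E)-3-(2,4-dibromophenyl)prop-2-enoate F1. Addition of Br2 in CH2Cl2 at 0 °C gives ethyl 2,3-dibromo-3-(2,4-dibromophenyl)propanoate F2. Treatment of F2 with NaN3 (3 equiv) in DMF at rt → 50 °C effects substitution and elimination to the α-azidocinnamate 4, and the route continues with step 2.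

Step 4 (high-temperature Cu decarboxylation; risk of partial debromination or Ullmann-type N-arylation). The fallback sets out from 6 and comes back at 9. Reduction of ester 6 with DIBAL-H (THF/toluene, −78 → 0 °C) gives (4,6-dibromo-1H-indol-2-yl)methanol F3. Oxidation with activated MnO2 (CH2Cl2, rt) gives 4,6-dibromo-1H-indole-2-carbaldehyde F4. Rhodium-catalysed decarbonylation of F4 ([Rh(dppp)2]Cl, 5 mol%, xylene, reflux) then delivers 9 without passing through the acid.

Step 6 (second sulfenylation must occur next to the peri 4-Br and rearrange). The fallback sets out from 9 and comes back at 12; it installs the C2 sulfur first through an oxindole. Oxidation of 9 with pyridinium tribromide (3 equiv, t-BuOH/H2O, rt) gives 3,3,4,6-tetrabromoindolin-2-one F5. Zn dust in AcOH at rt removes the two C3 bromines to give 4,6-dibromoindolin-2-one F6. Lawesson's reagent (THF/toluene, 60 °C) gives 4,6-dibromoindoline-2-thione F7. S-Methylation with MeI/K2CO3 in acetone gives 4,6-dibromo-2-(methylsulfanyl)-1H-indole F8. C3 sulfenylation of this electron-rich indole with MeSCl (DMF, 0 °C) gives target 12.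

**Further compounds**
F1 | step 1 | ethyl (E)-3-(2,4-dibromophenyl)prop-2-enoate | CCOC(=O)/C=C/c1ccc(Br)cc1Br
F2 | step 1 | ethyl 2,3-dibromo-3-(2,4-dibromophenyl)propanoate (racemic anti adduct, 2R*,3S*) | CCOC(=O)C(Br)C(Br)c1ccc(Br)cc1Br
F3 | step 4 | (4,6-dibromo-1H-indol-2-yl)methanol | OCc1cc2c(Br)cc(Br)cc2[nH]1
F4 | step 4 | 4,6-dibromo-1H-indole-2-carbaldehyde | O=Cc1cc2c(Br)cc(Br)cc2[nH]1
F5 | step 6 | 3,3,4,6-tetrabromoindolin-2-one | O=C1Nc2cc(Br)cc(Br)c2C1(Br)Br
F6 | step 6 | 4,6-dibromoindolin-2-one | O=C1Cc2c(Br)cc(Br)cc2N1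
F7 | step 6 | 4,6-dibromoindoline-2-thione | S=C1Cc2c(Br)cc(Br)cc2N1
F8 | step 6 | 4,6-dibromo-2-(methylsulfanyl)-1H-indole | CSc1cc2c(Br)cc(Br)cc2[nH]1
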